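## Structural features

δ‑Tocopherol is a chroman: aromatic ring A (C4a to C8a) is fused to dihydropyran ring B (O1, C2, C3, C4), with a free phenol at C6 and a methyl group at C8. C2 is a fully substituted, oxygen‑bearing carbon that carries O1, a methyl group, C3 of ring B and C1' of a saturated 4',8',12'‑trimethyltridecyl chain. The three stereocentres (2R, 4'R, 8'R) are not adjacent: three methylene groups separate C2 from C4' and C4' from C8', so none can steer another, and every epimer is a diastereomer that is very hard to detect or remove. The electron‑rich 4‑alkoxyphenol is easily oxidised to a quinone, and the tertiary alkyl aryl ether C2–O1 can ionise under strong acid, which would scramble C2. The chain centres are best taken unchanged from natural phytol, so the real difficulty is C2, whose three carbon substituents (CH3, the CH2 of ring B, the CH2 of the chain) are too alike for dependable face discrimination by a catalyst. The key step uses the fact that O1, CH3 and C1' on C2 form the pattern of a chain methyl carbinol, while C3–C4–C4a is a 2‑arylethyl group. C2–C3 can therefore be made by a stereospecific shift of that group from boron onto the carbinol carbon, and ring B is closed afterwards at O1–C8a without touching C2.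

## Logic of the disconnections

19 ⇒ 17 (through 18): the O1–C8a bond of ring B is cut and the arene is taken back to the quinone level. This is the ring bond whose formation does not involve C2, so the stereocentre can be finished on an open chain. The forward step must exchange the aryl C–O bond and leave C2–O intact, which calls for mild acid and the hemiketal pathway.

17 ⇒ 16: the two ring carbonyls are traced back to two aryl methyl ethers (functional group change only). The ethers make the ring inert to organolithium and peroxide. The demand is an oxidant that removes both at the end and spares the tertiary alcohol.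

16 ⇒ 15: C2–O is exchanged for C2–B. This turns the carbinol into the product of a boron‑based C–C bond formation. The forward oxidation must go with complete retention.

15 ⇒ 7 + 12: the C2–C3 bond is cut. This divides the molecule into a C18 chain half and a C11 arene half, reduces the quaternary stereocentre to a secondary carbinol centre and leaves the arene half achiral. The forward step needs lithiation and borylation with retention, migration with inversion, a carbanion that keeps its configuration until trapped, and a boron partner small enough to be trapped quickly.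

7 ⇒ 4 + 5: the ester C(=O)–O bond is cut. The forward acylation of a secondary alcohol by a hindered acyl chloride must not touch the carbinol C–O bond.

4 ⇒ 3: the carbinol C2–H bond is cut (ketone reduction). The only new stereocentre of the chain half then comes from a flat methyl ketone. The demand is near‑perfect face selection between methyl and a long unbranched chain, for which an enzyme is the best tool.

3 ⇒ 1: the ketone carbonyl is traced to the C2=C3 double bond of 1. All chain carbons and both methyl‑bearing centres then come from the chiral pool. The demand is clean oxidative cleavage of one alkene.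

12 ⇒ 11: the C–B and C–H bonds across the vinyl group are cut. The forward step must place boron on the terminal carbon.

11 ⇒ 10: the C=C bond is cut back to an aldehyde and a one‑carbon ylide.

10 ⇒ 9: one O–CH3 bond is cut.

9 ⇒ 8: the aryl C–CHO bond ortho to the hydroxyl is cut. Only one ortho position of 8 is free, so the regiochemistry is fixed by the substrate.

## Other disconnections considered

Alternative 1: The cut is C2–C1', made on an intact chroman.
- Forward step: ester A2, the (3R,4R,8R)‑4,8,12‑trimethyltridec‑1‑en‑3‑yl ester of 6‑(benzyloxy)‑8‑methylchroman‑2‑carboxylic acid, is enolised with LiN(SiMe3)2 and silylated with Me3SiCl. The silyl ketene acetal undergoes an Ireland–Claisen shift through a chair to acid A1, which has C2 arranged as in the target with CO2H in place of CH3 (the descriptor reads 2S only because the priorities change).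
- In favour: a [3,3] shift is a dependable way to build a quaternary centre, and a racemic chroman acid suffices because C2 is flattened in the enolate.
- Better than the chosen plan on one point: ring B is present from the start, so there is no late ring closure and the C2–O1 bond is never exposed to ionising conditions.
- Against: C2 depends on two elements, the C3' carbinol configuration and the ketene acetal geometry (set by lithium chelation to O1). A chair model with O1 syn to the silyloxy group calls for the 3R carbinol, an extra stereocentre next to C4' that must be built and is then destroyed.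
- Against: the chain half is no longer the C18 unit that phytol gives in one step, CO2H must afterwards be reduced to CH3 in about three operations, and the alkene must be hydrogenated.
- Comparison: mechanistically the two plans are equal in kind, since both transfer carbinol chirality stereospecifically, but the chosen plan needs one control element instead of two. In step economy the alternative is clearly longer.

Alternative 2: No skeletal bond is cut; the C–H bonds at C4' and C8' are.
- Forward step: triene acetate A4 is hydrogenated with [Ir(cod)(L)]B[C6H3(CF3)2]4 (monovalent iridium, L a chiral pyridyl phosphinite P,N ligand) to A3, which saturates three alkenes and creates both chain centres at once.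
- In favour: two stereocentres arise in one catalytic, waste‑free step.
- Better than the chosen plan on one point: if A4, the acetate of a natural triene obtainable from plant oils, is accepted as a purchasable material, the route is about three steps.
- Against: C2 is not addressed but inherited. If A4 had to be made, C2 and two E‑trisubstituted alkenes would be needed first, which brings back the C2 problem and adds control of alkene geometry.
- Against: face selection at two unfunctionalised alkenes rests on the catalyst alone, and any wrong addition gives a diastereomer that cannot be removed.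
- Comparison: in structure the two plans are equal in that both take part of the stereochemistry from nature, but the chosen plan takes C4' and C8' as fixed sp3 centres with no selectivity question. In mechanism the alternative relies on catalyst control where the chosen plan relies on stereospecific transfer.

Alternative 3: The cut is the C2–CH3 bond.
- Forward step: chromone A6, turned into a silyloxybenzopyrylium ion by a silyl triflate, takes up methyl from Al(CH3)3 under copper thiophene‑2‑carboxylate (monovalent copper) and a chiral phosphoramidite to give chromanone A5.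
- In favour: chirality is catalytic and no enantiopure carbinol is needed. The flat precursor is easy to assemble, and its chain acid could come from 3 by haloform cleavage.
- Equal or better than the chosen plan on one point: ring B is present, so no late ring closure is needed.
- Against: C2 depends on face selection by the catalyst at a tetrasubstituted carbon of low electrophilicity. Anything short of complete selectivity leaves the 2‑epimer, which is not separable in practice.
- Against: Al(CH3)3 is pyrophoric, the C4 carbonyl must be removed afterwards and the benzyl ether cleaved.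
- Comparison: step economy is about equal. The mechanism is reagent control against substrate‑encoded stereospecificity, where the chosen plan passes on the purity of an enzymatically made carbinol.

Key step: step 8

Remark: natural (E)‑(7R,11R)‑phytol is taken as a purchasable single stereoisomer; its two methyl‑bearing centres become C4' and C8' unchanged.
Remark: the diol on boron is a spectator, so the primary boronate is carried as its six‑membered neopentyl glycol ester, which should be captured faster than a pinacol ester by the hindered, short‑lived tertiary organolithium; skeleton and bond formed are unchanged.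
Remark: configuration check: replacing the C2 hydrogen of the 2R methyl carbinol by C3, with the oxygen function left in place, corresponds to 2R in the target, so the 2R ester 7 is the correct precursor.

Step 1
Reactants: 1 (2E,7R,11R)‑3,7,11,15‑tetramethylhexadec‑2‑en‑1‑ol (natural phytol)
Product: 3 (6R,10R)‑6,10,14‑trimethylpentadecan‑2‑one, via secondary ozonide 2 (not isolated)
Conditions: O3, CH2Cl2, −78 °C; then Me2S, −78 °C to rt
Reagents that add atoms: ozone, [O-][O+]=O
Why: Ozonolysis with reductive work‑up: ozone adds to the only C=C, the ozonide 2 is reduced by Me2S to the methyl ketone and hydroxyacetaldehyde. C7 and C11 of 1 are remote sp3 centres and are not touched, and the alkene geometry of the starting material is irrelevant.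

Step 2
Reactants: 3 (6R,10R)‑6,10,14‑trimethylpentadecan‑2‑one
Product: 4 (2R,6R,10R)‑6,10,14‑trimethylpentadecan‑2‑ol
Conditions: Lactobacillus brevis alcohol dehydrogenase, NADP+ (cat.), MgCl2, i‑PrOH, phosphate buffer pH 7/MTBE, 30 °C
Reagents that add atoms: none
Why: Enzymatic ketone reduction: this anti‑Prelog dehydrogenase delivers the NADPH hydride to the si face of methyl ketones, so methyl and long chain are told apart and C2 is set as R by the enzyme. 2‑Propanol regenerates the cofactor, and the remote C6 and C10 centres neither influence nor suffer from the step.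

Step 3
Reactants: 4 (2R,6R,10R)‑6,10,14‑trimethylpentadecan‑2‑ol; 5 2,4,6‑tri(propan‑2‑yl)benzoyl chloride
Product: 7 (2R,6R,10R)‑6,10,14‑trimethylpentadecan‑2‑yl 2,4,6‑tri(propan‑2‑yl)benzoate, via sodium alkoxide 6 (not isolated)
Conditions: NaH, THF, 0 °C to rt; then 5, 0 °C to 60 °C
Reagents that add atoms: none
Why: O‑Acylation of a preformed alkoxide by a hindered aroyl chloride (addition–elimination at the acyl carbon). The carbinol C–O bond is not broken, so 2R is retained, and the twisted triisopropylaryl ester is the directing and leaving group needed in step 8.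

Step 4
Reactants: 8 4‑methoxy‑2‑methylphenol
Product: 9 2‑hydroxy‑5‑methoxy‑3‑methylbenzaldehyde
Conditions: MgCl2, Et3N, (CH2O)n, MeCN, reflux; aq HCl
Reagents that add atoms: paraformaldehyde (as formaldehyde), C=O
Why: Magnesium‑mediated ortho‑formylation of a phenol (Casnati–Skattebøl): the magnesium phenoxide delivers formaldehyde to the ortho carbon and a second formaldehyde oxidises the hydroxymethyl stage by hydride transfer. Only one ortho position of 8 is free, so the aldehyde can enter only at the future C4a.

Step 5
Reactants: 9 2‑hydroxy‑5‑methoxy‑3‑methylbenzaldehyde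
Product: 10 2,5‑dimethoxy‑3‑methylbenzaldehyde
Conditions: MeI, K2CO3, DMF, rt
Reagents that add atoms: iodomethane, CI
Why: Williamson ether synthesis on the phenoxide; the aldehyde has no α‑hydrogen and is inert to carbonate. The para‑dimethoxy pattern is a latent quinone that survives the organolithium step.

Step 6
Reactants: 10 2,5‑dimethoxy‑3‑methylbenzaldehyde
Product: 11 1‑ethenyl‑2,5‑dimethoxy‑3‑methylbenzene
Conditions: Ph3PCH3Br, KOtBu, THF, 0 °C to rt
Reagents that add atoms: methyltriphenylphosphonium bromide, C[P+](c1ccccc1)(c1ccccc1)c1ccccc1.[Br-]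
Why: Wittig methylenation with the non‑stabilised ylide; the aldehyde is the only electrophile in 10.

Step 7
Reactants: 11 1‑ethenyl‑2,5‑dimethoxy‑3‑methylbenzene
Product: 12 2‑[2‑(2,5‑dimethoxy‑3‑methylphenyl)ethyl]‑5,5‑dimethyl‑1,3,2‑dioxaborinane
Conditions: bis(neopentyl glycolato)diboron, CuCl (cat.), Xantphos (cat.), NaOtBu (cat.), MeOH, THF, rt
Reagents that add atoms: bis(neopentyl glycolato)diboron, CC1(C)COB(OC1)B1OCC(C)(C)CO1
Why: Copper‑catalysed protoboration of a vinylarene: the copper boryl species adds across the alkene with copper at the benzylic carbon and boron at the terminal carbon, and methanol protonates the C–Cu bond. This regiochemistry gives the linear 2‑arylethyl boronate directly as the six‑membered ester wanted for step 8.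

Step 8
Reactants: 7 (2R,6R,10R)‑6,10,14‑trimethylpentadecan‑2‑yl 2,4,6‑tri(propan‑2‑yl)benzoate; 12 2‑[2‑(2,5‑dimethoxy‑3‑methylphenyl)ethyl]‑5,5‑dimethyl‑1,3,2‑dioxaborinane
Product: 15 2‑[(3S,7R,11R)‑1‑(2,5‑dimethoxy‑3‑methylphenyl)‑3,7,11,15‑tetramethylhexadecan‑3‑yl]‑5,5‑dimethyl‑1,3,2‑dioxaborinane, via lithiated benzoate 13 (not isolated), via boron ate complex 14 (not isolated)
Conditions: 7, TMEDA (6 equiv), sec‑butyllithium (1.6 equiv), cyclopentyl methyl ether, −60 °C, 2 h; then 12 (2 equiv), −60 °C, 1 h; then warm to 40 °C; aq NH4Cl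
Reagents that add atoms: none
Why: sec‑Butyllithium with TMEDA, coordinated to the ester carbonyl, removes the C2 proton of 7 with retention to give the dipole‑stabilised, non‑mesomeric organolithium 13, which should keep its configuration at −60 °C in cyclopentyl methyl ether. The primary boronate 12 is captured at the C–Li bond, again with retention, to give ate complex 14. On warming, the 2‑arylethyl group shifts from boron to C2 antiperiplanar to the departing triisopropylbenzoate, so C2–C3 forms with inversion at carbon (stereospecific 1,2‑metallate rearrangement); the closest known reaction class is the lithiation–borylation of secondary dialkyl 2,4,6‑triisopropylbenzoates with primary boronic esters. No ring is closed. The new stereocentre C2 is controlled only by the 2R carbinol configuration of 7: the net outcome equals substitution of the C2 hydrogen by C3 with the oxygen function (now boron, later hydroxyl) left in place, which is the arrangement that becomes 2R in the target. The step needs α‑deprotonation instead of attack at the carbonyl, which the two ortho isopropyl groups enforce; it needs borylation before the hindered organolithium decays, which the unhindered six‑membered primary boronate and the low temperature should secure; and it needs migration of carbon in preference to a ring oxygen, which the primary alkyl group and the good carboxylate leaving group favour. Surplus base is quenched harmlessly by the excess of 12, and the C6 and C10 centres are remote spectators.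

Step 9
Reactants: 15 2‑[(3S,7R,11R)‑1‑(2,5‑dimethoxy‑3‑methylphenyl)‑3,7,11,15‑tetramethylhexadecan‑3‑yl]‑5,5‑dimethyl‑1,3,2‑dioxaborinane
Product: 16 (3R,7R,11R)‑1‑(2,5‑dimethoxy‑3‑methylphenyl)‑3,7,11,15‑tetramethylhexadecan‑3‑ol
Conditions: H2O2 (30% aq), NaOH (2 M aq), THF, 0 °C to rt
Reagents that add atoms: hydrogen peroxide, OO
Why: Oxidation of a C–B bond by alkaline hydrogen peroxide: hydroperoxide adds to boron and the tertiary alkyl group migrates to oxygen with retention, which places the future O1 on C2 in the 2R arrangement. The aryl ethers and the arene are inert to these conditions.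

Step 10
Reactants: 16 (3R,7R,11R)‑1‑(2,5‑dimethoxy‑3‑methylphenyl)‑3,7,11,15‑tetramethylhexadecan‑3‑ol
Product: 17 2‑[(3R,7R,11R)‑3‑hydroxy‑3,7,11,15‑tetramethylhexadecyl]‑6‑methylcyclohexa‑2,5‑diene‑1,4‑dione
Conditions: (NH4)2Ce(NO3)6 (2.5 equiv), MeCN/H2O, 0 °C, 16 added to the oxidant
Reagents that add atoms: water, O
Why: Oxidative demethylation of a para‑dimethoxyarene by tetravalent cerium: two one‑electron oxidations with attack of water at the two methoxy‑bearing carbons release methanol and give the para‑quinone. The tertiary alcohol cannot be oxidised and the short, cold contact with aqueous acid should not ionise it; adding 16 to the oxidant keeps the concentration of unoxidised arene low and so disfavours radical‑cation coupling at the two free ring positions.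

Step 11
Reactants: 17 2‑[(3R,7R,11R)‑3‑hydroxy‑3,7,11,15‑tetramethylhexadecyl]‑6‑methylcyclohexa‑2,5‑diene‑1,4‑dione
Product: 19 (2R)‑2,8‑dimethyl‑2‑[(4R,8R)‑4,8,12‑trimethyltridecyl]‑3,4‑dihydro‑2H‑chromen‑6‑ol (δ‑tocopherol), via hydroquinone 18 (not isolated)
Conditions: H2 (1 atm), Pd/C, EtOAc, rt; filter under Ar; then p‑TsOH·H2O (cat.), degassed PhMe, 60 °C
Reagents that add atoms: none
Why: Reductive cyclisation of a hydroxyalkyl quinone: hydrogenation gives hydroquinone 18, and under acid the tertiary hydroxyl adds to C8a of the ring‑protonated keto tautomer (or of a trace of 17 acting as redox carrier) in a 6‑exo‑trig sense to give a cyclic hemiketal, which loses the C8a hydroxyl as water and rearomatises. The aryl C–O bond is the one exchanged and C2–O is never broken, so C2 stays R; mild acid and moderate temperature are chosen so that ionisation at C2 does not compete.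

## Compound list

1 | (2E,7R,11R)‑3,7,11,15‑tetramethylhexadec‑2‑en‑1‑ol (natural phytol) | CC(C)CCC[C@@H](C)CCC[C@@H](C)CCC/C(C)=C/CO | starting material
2 | {5‑methyl‑5‑[(4R,8R)‑4,8,12‑trimethyltridecyl]‑1,2,4‑trioxolan‑3‑yl}methanol (secondary ozonide, ring carbons as a mixture) | OCC1OOC(C)(CCC[C@H](C)CCC[C@H](C)CCCC(C)C)O1 | intermediate
3 | (6R,10R)‑6,10,14‑trimethylpentadecan‑2‑one | CC(=O)CCC[C@H](C)CCC[C@H](C)CCCC(C)C | intermediate
4 | (2R,6R,10R)‑6,10,14‑trimethylpentadecan‑2‑ol | C[C@@H](O)CCC[C@H](C)CCC[C@H](C)CCCC(C)C | intermediate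
5 | 2,4,6‑tri(propan‑2‑yl)benzoyl chloride | CC(C)c1cc(C(C)C)c(C(Cl)=O)c(C(C)C)c1 | starting material
6 | sodium (2R,6R,10R)‑6,10,14‑trimethylpentadecan‑2‑olate | [Na+].C[C@@H]([O-])CCC[C@H](C)CCC[C@H](C)CCCC(C)C | intermediate
7 | (2R,6R,10R)‑6,10,14‑trimethylpentadecan‑2‑yl 2,4,6‑tri(propan‑2‑yl)benzoate | CC(C)c1cc(C(C)C)c(C(=O)O[C@H](C)CCC[C@H](C)CCC[C@H](C)CCCC(C)C)c(C(C)C)c1 | intermediate
8 | 4‑methoxy‑2‑methylphenol | COc1ccc(O)c(C)c1 | starting material
9 | 2‑hydroxy‑5‑methoxy‑3‑methylbenzaldehyde | COc1cc(C)c(O)c(C=O)c1 | intermediate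
10 | 2,5‑dimethoxy‑3‑methylbenzaldehyde | COc1cc(C)c(OC)c(C=O)c1 | intermediate
11 | 1‑ethenyl‑2,5‑dimethoxy‑3‑methylbenzene | COc1cc(C)c(OC)c(C=C)c1 | intermediate
12 | 2‑[2‑(2,5‑dimethoxy‑3‑methylphenyl)ethyl]‑5,5‑dimethyl‑1,3,2‑dioxaborinane | COc1cc(C)c(OC)c(CCB2OCC(C)(C)CO2)c1 | intermediate
13 | (2R,6R,10R)‑2‑lithio‑6,10,14‑trimethylpentadecan‑2‑yl 2,4,6‑tri(propan‑2‑yl)benzoate (TMEDA‑ligated) | CC(C)c1cc(C(C)C)c(C(=O)O[C@]([Li])(C)CCC[C@H](C)CCC[C@H](C)CCCC(C)C)c(C(C)C)c1 | intermediate
14 | lithium ate complex of 12 bonded at boron to C2 of the (2R,6R,10R)‑2‑[2,4,6‑tri(propan‑2‑yl)benzoyloxy]‑6,10,14‑trimethylpentadecan‑2‑yl group | [Li+].COc1cc(C)c(OC)c(CC[B-]2(OCC(C)(C)CO2)[C@@](C)(CCC[C@H](C)CCC[C@H](C)CCCC(C)C)OC(=O)c2c(C(C)C)cc(C(C)C)cc2C(C)C)c1 | intermediate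
15 | 2‑[(3S,7R,11R)‑1‑(2,5‑dimethoxy‑3‑methylphenyl)‑3,7,11,15‑tetramethylhexadecan‑3‑yl]‑5,5‑dimethyl‑1,3,2‑dioxaborinane | COc1cc(C)c(OC)c(CC[C@@](C)(CCC[C@H](C)CCC[C@H](C)CCCC(C)C)B2OCC(C)(C)CO2)c1 | intermediate
16 | (3R,7R,11R)‑1‑(2,5‑dimethoxy‑3‑methylphenyl)‑3,7,11,15‑tetramethylhexadecan‑3‑ol | COc1cc(C)c(OC)c(CC[C@@](C)(CCC[C@H](C)CCC[C@H](C)CCCC(C)C)O)c1 | intermediate
17 | 2‑[(3R,7R,11R)‑3‑hydroxy‑3,7,11,15‑tetramethylhexadecyl]‑6‑methylcyclohexa‑2,5‑diene‑1,4‑dione | CC1=CC(=O)C=C(CC[C@@](C)(CCC[C@H](C)CCC[C@H](C)CCCC(C)C)O)C1=O | intermediate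
18 | 2‑[(3R,7R,11R)‑3‑hydroxy‑3,7,11,15‑tetramethylhexadecyl]‑6‑methylbenzene‑1,4‑diol | Cc1cc(O)cc(CC[C@@](C)(CCC[C@H](C)CCC[C@H](C)CCCC(C)C)O)c1O | intermediate
19 | (2R)‑2,8‑dimethyl‑2‑[(4R,8R)‑4,8,12‑trimethyltridecyl]‑3,4‑dihydro‑2H‑chromen‑6‑ol (δ‑tocopherol) | Cc1cc(O)cc2c1O[C@](C)(CCC[C@H](C)CCC[C@H](C)CCCC(C)C)CC2 | target

## Step count and least certain steps

Total: 11 steps. Longest linear sequence: 8 steps (8 to 19 through steps 4 to 11); the chain branch (1 to 7, steps 1 to 3) joins at step 8.

Step 8 (key step). The most likely failure is incomplete α‑deprotonation of 7 together with thermal decay of the hindered tertiary organolithium before it is borylated, because both events are slow at the only temperature at which the carbanion survives. A second failure is migration of a ring oxygen instead of carbon in the crowded ate complex. The fallback sets out from 1 and 8, comes back at 16, and takes C2 from C3 of 1 instead of from boron chemistry. Sharpless asymmetric epoxidation of 1 (Ti(OiPr)4, D‑(−)‑diethyl tartrate, t‑BuOOH, 4 Å sieves, CH2Cl2, −20 °C) should give [(2R,3R)‑3‑methyl‑3‑[(4R,8R)‑4,8,12‑trimethyltridecyl]oxiran‑2‑yl]methanol F1. Hydride opening at the less substituted C2 with NaAlH2(OCH2CH2OCH3)2 in THF leaves the C3–O bond intact and gives (3R,7R,11R)‑3,7,11,15‑tetramethylhexadecane‑1,3‑diol F2, and TsCl in pyridine sulfonylates only the primary hydroxyl to give (3R,7R,11R)‑3‑hydroxy‑3,7,11,15‑tetramethylhexadecyl 4‑methylbenzenesulfonate F3. In parallel 8 is brominated at its one free ortho position (NBS, MeCN) to 2‑bromo‑4‑methoxy‑6‑methylphenol F4, methylated (MeI, K2CO3) to 1‑bromo‑2,5‑dimethoxy‑3‑methylbenzene F5 and converted with Mg in THF into (2,5‑dimethoxy‑3‑methylphenyl)magnesium bromide F6. An excess of F6 (one equivalent is consumed by the tertiary hydroxyl) displaces the sulfonate of F3 under Li2CuCl4 catalysis to give 16.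

Step 7. Regiochemical leakage in the copper boryl insertion (boron entering at the benzylic carbon) and partial hydrolysis of the six‑membered boronic ester during purification are the likely problems. The fallback sets out from 11 and comes back at 12 through iridium‑catalysed hydroboration, a different bond‑forming event. Pinacolborane with [Ir(cod)Cl]2 and dppe in CH2Cl2 should give the linear 2‑[2‑(2,5‑dimethoxy‑3‑methylphenyl)ethyl]‑4,4,5,5‑tetramethyl‑1,3,2‑dioxaborolane F7. NaIO4 and NH4OAc in aqueous acetone cleave the pinacol unit to [2‑(2,5‑dimethoxy‑3‑methylphenyl)ethyl]boronic acid F8, and condensation with 2,2‑dimethylpropane‑1,3‑diol over MgSO4 gives 12.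

Step 2. Slow, incomplete turnover is likely because the C18 ketone is almost insoluble in the aqueous phase, and face selection may be imperfect with so long a chain. The fallback sets out from 3 and comes back at 4 (and, for the other epimer, at 7); it replaces asymmetric reduction by epimer‑selective acylation. NaBH4 in MeOH gives (6R,10R)‑6,10,14‑trimethylpentadecan‑2‑ol as both C2 epimers F9. Immobilised Candida antarctica lipase B with vinyl acetate in hexane should acetylate only the 2R epimer to (2R,6R,10R)‑6,10,14‑trimethylpentadecan‑2‑yl acetate F10 and leave (2S,6R,10R)‑6,10,14‑trimethylpentadecan‑2‑ol F11, which is separated by chromatography. K2CO3 in MeOH converts F10 into 4, and a Mitsunobu esterification of F11 with 2,4,6‑tri(propan‑2‑yl)benzoic acid (PPh3, diisopropyl azodicarboxylate, THF) gives 7 with inversion, so both epimers are used.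

Step 10. Oxidative coupling of the arene radical cation at the two unsubstituted ring positions, and further oxidation of the electron‑rich quinone, are the likely losses, because this ring is less substituted than that of the fully methylated tocopherols. The fallback sets out from 16 and comes back at 17; it replaces the chemical oxidant by anodic ketalisation. Electrolysis at a platinum anode in KOH/MeOH at 0 °C should give (3R,7R,11R)‑3,7,11,15‑tetramethyl‑1‑(3,3,6,6‑tetramethoxy‑5‑methylcyclohexa‑1,4‑dien‑1‑yl)hexadecan‑3‑ol F12, in which methoxide traps the oxidised ring before it can couple, and dilute aqueous acetic acid in THF hydrolyses both ketals to 17.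

Step 11. Partial ionisation of the tertiary C2–O bond under acid would erode the configuration at C2; the risk is real because the less substituted ring of the δ series is protonated less readily than a fully methylated one. The fallback sets out from 18 (made by the hydrogenation stage alone) and comes back at 19; it forms O1–C8a by cross‑coupling, in which C2–O cannot ionise. Selective silylation of the unhindered phenol (i‑Pr3SiCl, imidazole, DMF) gives 2‑[(3R,7R,11R)‑3‑hydroxy‑3,7,11,15‑tetramethylhexadecyl]‑6‑methyl‑4‑{[tri(propan‑2‑yl)silyl]oxy}phenol F13. PhNTf2 and Cs2CO3 convert the remaining hindered phenol into 2‑[(3R,7R,11R)‑3‑hydroxy‑3,7,11,15‑tetramethylhexadecyl]‑6‑methyl‑4‑{[tri(propan‑2‑yl)silyl]oxy}phenyl trifluoromethanesulfonate F14. Intramolecular aryl etherification (Pd(OAc)2, 2‑(di‑tert‑butylphosphino)‑1,1'‑binaphthyl, Cs2CO3, PhMe, 80 °C), in which the tertiary alkoxide has no hydrogen on the carbinol carbon to lose, gives {[(2R)‑2,8‑dimethyl‑2‑[(4R,8R)‑4,8,12‑trimethyltridecyl]‑3,4‑dihydro‑2H‑chromen‑6‑yl]oxy}tri(propan‑2‑yl)silane F15, and Bu4NF in THF releases 19.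

## Further compounds

F1 | step 8 | [(2R,3R)‑3‑methyl‑3‑[(4R,8R)‑4,8,12‑trimethyltridecyl]oxiran‑2‑yl]methanol | OC[C@H]1O[C@]1(C)CCC[C@H](C)CCC[C@H](C)CCCC(C)C
F2 | step 8 | (3R,7R,11R)‑3,7,11,15‑tetramethylhexadecane‑1,3‑diol | OCC[C@@](C)(CCC[C@H](C)CCC[C@H](C)CCCC(C)C)O
F3 | step 8 | (3R,7R,11R)‑3‑hydroxy‑3,7,11,15‑tetramethylhexadecyl 4‑methylbenzenesulfonate | Cc1ccc(cc1)S(=O)(=O)OCC[C@@](C)(CCC[C@H](C)CCC[C@H](C)CCCC(C)C)O
F4 | step 8 | 2‑bromo‑4‑methoxy‑6‑methylphenol | COc1cc(C)c(O)c(Br)c1
F5 | step 8 | 1‑bromo‑2,5‑dimethoxy‑3‑methylbenzene | COc1cc(C)c(OC)c(Br)c1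
F6 | step 8 | (2,5‑dimethoxy‑3‑methylphenyl)magnesium bromide | COc1cc(C)c(OC)c([Mg]Br)c1
F7 | step 7 | 2‑[2‑(2,5‑dimethoxy‑3‑methylphenyl)ethyl]‑4,4,5,5‑tetramethyl‑1,3,2‑dioxaborolane | COc1cc(C)c(OC)c(CCB2OC(C)(C)C(C)(C)O2)c1
F8 | step 7 | [2‑(2,5‑dimethoxy‑3‑methylphenyl)ethyl]boronic acid | COc1cc(C)c(OC)c(CCB(O)O)c1
F9 | step 2 | (6R,10R)‑6,10,14‑trimethylpentadecan‑2‑ol, both C2 epimers | CC(O)CCC[C@H](C)CCC[C@H](C)CCCC(C)C
F10 | step 2 | (2R,6R,10R)‑6,10,14‑trimethylpentadecan‑2‑yl acetate | CC(=O)O[C@H](C)CCC[C@H](C)CCC[C@H](C)CCCC(C)C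
F11 | step 2 | (2S,6R,10R)‑6,10,14‑trimethylpentadecan‑2‑ol | C[C@H](O)CCC[C@H](C)CCC[C@H](C)CCCC(C)C
F12 | step 10 | (3R,7R,11R)‑3,7,11,15‑tetramethyl‑1‑(3,3,6,6‑tetramethoxy‑5‑methylcyclohexa‑1,4‑dien‑1‑yl)hexadecan‑3‑ol | COC1(OC)C=C(C)C(OC)(OC)C(CC[C@@](C)(CCC[C@H](C)CCC[C@H](C)CCCC(C)C)O)=C1
F13 | step 11 | 2‑[(3R,7R,11R)‑3‑hydroxy‑3,7,11,15‑tetramethylhexadecyl]‑6‑methyl‑4‑{[tri(propan‑2‑yl)silyl]oxy}phenol | Cc1cc(O[Si](C(C)C)(C(C)C)C(C)C)cc(CC[C@@](C)(CCC[C@H](C)CCC[C@H](C)CCCC(C)C)O)c1O
F14 | step 11 | 2‑[(3R,7R,11R)‑3‑hydroxy‑3,7,11,15‑tetramethylhexadecyl]‑6‑methyl‑4‑{[tri(propan‑2‑yl)silyl]oxy}phenyl trifluoromethanesulfonate | Cc1cc(O[Si](C(C)C)(C(C)C)C(C)C)cc(CC[C@@](C)(CCC[C@H](C)CCC[C@H](C)CCCC(C)C)O)c1OS(=O)(=O)C(F)(F)F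
F15 | step 11 | {[(2R)‑2,8‑dimethyl‑2‑[(4R,8R)‑4,8,12‑trimethyltridecyl]‑3,4‑dihydro‑2H‑chromen‑6‑yl]oxy}tri(propan‑2‑yl)silane | Cc1cc(O[Si](C(C)C)(C(C)C)C(C)C)cc2c1O[C@](C)(CCC[C@H](C)CCC[C@H](C)CCCC(C)C)CC2
A1 | alternative 1 | (2S)‑6‑(benzyloxy)‑8‑methyl‑2‑[(2E,4R,8R)‑4,8,12‑trimethyltridec‑2‑en‑1‑yl]‑3,4‑dihydro‑2H‑chromene‑2‑carboxylic acid | Cc1cc(OCc3ccccc3)cc2c1O[C@](C(=O)O)(C/C=C/[C@H](C)CCC[C@H](C)CCCC(C)C)CC2
A2 | alternative 1 | (3R,4R,8R)‑4,8,12‑trimethyltridec‑1‑en‑3‑yl 6‑(benzyloxy)‑8‑methyl‑3,4‑dihydro‑2H‑chromene‑2‑carboxylate (C2 of the chroman either way) | C=C[C@@H](OC(=O)C1CCc2cc(OCc3ccccc3)cc(C)c2O1)[C@H](C)CCC[C@H](C)CCCC(C)C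
A3 | alternative 2 | (2R)‑2,8‑dimethyl‑2‑[(4R,8R)‑4,8,12‑trimethyltridecyl]‑3,4‑dihydro‑2H‑chromen‑6‑yl acetate | CC(=O)Oc1cc(C)c2O[C@](C)(CCC[C@H](C)CCC[C@H](C)CCCC(C)C)CCc2c1
A4 | alternative 2 | (2R)‑2,8‑dimethyl‑2‑[(3E,7E)‑4,8,12‑trimethyltrideca‑3,7,11‑trien‑1‑yl]‑3,4‑dihydro‑2H‑chromen‑6‑yl acetate | CC(=O)Oc1cc(C)c2O[C@](C)(CC/C=C(\C)CC/C=C(\C)CCC=C(C)C)CCc2c1
A5 | alternative 3 | (2R)‑6‑(benzyloxy)‑2,8‑dimethyl‑2‑[(4R,8R)‑4,8,12‑trimethyltridecyl]‑2,3‑dihydro‑4H‑chromen‑4‑one | Cc1cc(OCc3ccccc3)cc2c1O[C@](C)(CCC[C@H](C)CCC[C@H](C)CCCC(C)C)CC2=O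
A6 | alternative 3 | 6‑(benzyloxy)‑8‑methyl‑2‑[(4R,8R)‑4,8,12‑trimethyltridecyl]‑4H‑chromen‑4‑one | Cc1cc(OCc3ccccc3)cc2c1OC(CCC[C@H](C)CCC[C@H](C)CCCC(C)C)=CC2=O
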